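**Retrosynthetic overview** (carotenoid numbering; ring B = hydroxylated acetylenic end, ring E = epsilon end)
1. Last cut at C11=C12: E-selective Wittig of a ring-B C15 tributylphosphonium salt with a ring-E C25 polyenal, itself made from a ring-E C15 triphenylphosphonium salt and the C10 trienedial (C11'=C12').
2. Ring E is formed first (step 1): enantioselective proton-initiated cation–olefin cyclisation of open-chain pseudoionone (C1'–C6' bond, loss of H-4'), which sets 6'R.
3. Ring B is formed second (step 10): proton-initiated cation–olefin cyclisation of an open-chain C15 phosphonium salt that already holds the 3-hydroxyl and the 7,8-triple bond (C1–C6 bond, loss of H-6).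
4. C3 comes from (S)-epichlorohydrin (isopropenyl Grignard, then acetylide); the open chain is completed by carboalumination/iodination and Sonogashira coupling with (E)-3-methylpent-2-en-4-yn-1-ol.

Assumption: the target is all-trans (3R,6'R)-7,8-didehydro-β,ε-caroten-3-ol (crocoxanthin); geometrically pure (3E,5E)-pseudoionone, the C10 trienedial and (E)-3-methylpent-2-en-4-yn-1-ol are taken as commercial.

**Step 1**
Reactants: 1 (3E,5E)-pseudoionone
Product: 2 (R)-α-ionone
Conditions: chiral acid IDPi, HN[P(=NSO2CF3)(O2C20H10Ar2)]2 with Ar = 3,5-(CF3)2C6H3 (5 mol%, as the enantiomer that leads to the 6R ring), (CF3)3COH–CHCl3, −30 °C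
Reagents that add atoms: none
Why: Proposed new method: the confined chiral acid, anchored by hydrogen bonding to the dienone carbonyl, protonates C2 of the terminal alkene, the C1 cation is attacked by C6 through a chair fold held in the chiral anion pocket (this C–C bond formation sets 6R), and the counter-anion removes H-4 kinetically to give the α alkene instead of β-ionone; the closest known reaction types are the racemic H3PO4 cyclisation of pseudoionone to α-ionone and IDPi-catalysed enantioselective proton-initiated polyene cyclisations in fluorinated alcohols.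

**Step 2**
Reactants: 2 (R)-α-ionone
Product: 3 vinyl-α-ionol (both C3 epimers)
Conditions: CH2=CHMgBr (1.3 equiv), THF, −20 → 0 °C; aq. NH4Cl
Reagents that add atoms: vinylmagnesium bromide, C=C[Mg]Br
Why: Grignard 1,2-addition to the enone at low temperature leaves C6' untouched; the new carbinol centre forms unselectively and is erased in step 3.

**Step 3**
Reactants: 3 vinyl-α-ionol
Product: 4 ring-E C15 triphenylphosphonium bromide (9E)
Conditions: PPh3·HBr (1.05 equiv), MeOH, rt, 24 h; crystallise from EtOAc
Reagents that add atoms: triphenylphosphine hydrobromide, [Br-].c1ccc(cc1)[PH+](c1ccccc1)c1ccccc1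
Why: Acid-induced ionisation of the tertiary allylic alcohol and capture of the allyl cation by PPh3 at the primary terminus (SN1/SN2' phosphonium salt formation with allylic transposition) gives the conjugated E salt, which crystallises; C6' is not part of the cation.

**Step 4**
Reactants: 4 ring-E C15 triphenylphosphonium bromide, 5 (2E,4E,6E)-2,7-dimethylocta-2,4,6-trienedial
Product: 8 all-E ring-E C25 aldehyde, via phosphonium ylide 6 (not isolated), via Z-configured aldehyde isomer 7 (not isolated)
Conditions: 5 (3 equiv), 1,2-epoxybutane (5 equiv), EtOH, reflux, 20 h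
Reagents that add atoms: none
Why: Wittig olefination under base-free epoxide-mediated conditions (bromide-opened epoxybutane deprotonates 4 to ylide 6) olefinates one formyl group of the excess dialdehyde, the hindered Z isomer 7 at the new bond equilibrates thermally to E at reflux, and the neutral medium avoids epimerisation at C6'.

**Step 5**
Reactants: 9 (S)-epichlorohydrin
Product: 10 (2S)-1-chloro-4-methylpent-4-en-2-ol
Conditions: CH2=C(CH3)MgBr (1.2 equiv), CuI (10 mol%), THF, −40 → −20 °C; aq. NH4Cl
Reagents that add atoms: isopropenylmagnesium bromide, CC(=C)[Mg]Br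
Why: Copper-catalysed Grignard opening of the epoxide at its unsubstituted carbon (SN2) leaves the C–O bond of the stereocentre intact, so the configuration of 9 is carried over unchanged.

**Step 6**
Reactants: 10 (2S)-1-chloro-4-methylpent-4-en-2-ol
Product: 12 (4S)-2-methylhept-1-en-6-yn-4-ol, via epoxide 11 (not isolated)
Conditions: LiC≡CH·H2NCH2CH2NH2 (3 equiv), DMSO, 0 °C → rt; aq. NH4Cl
Reagents that add atoms: lithium acetylide–ethylenediamine complex, [Li+].[C-]#C.NCCN
Why: The first equivalent of acetylide closes the chlorohydrin to epoxide 11 (intramolecular Williamson reaction) and the second opens it at the terminal carbon (SN2 epoxide alkynylation), again without touching the carbinol C–O bond.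

**Step 7**
Reactants: 12 (4S)-2-methylhept-1-en-6-yn-4-ol
Product: 14 (1E,4S)-1-iodo-2,6-dimethylhepta-1,6-dien-4-ol, via alkenylalane 13 (not isolated)
Conditions: AlMe3 (3 equiv), Cp2ZrCl2 (0.3 equiv), CH2Cl2, 0 °C → rt; then I2 (1.3 equiv), THF, −30 → 0 °C; aq. Rochelle salt
Reagents that add atoms: trimethylaluminium, C[Al](C)C; iodine, II
Why: Negishi zirconium-catalysed carboalumination adds Me–Al syn across the terminal alkyne with methyl on the internal carbon (the 1,1-disubstituted alkene is inert), and iodinolysis of the C–Al bond with retention gives the E iodide.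

**Step 8**
Reactants: 14 (1E,4S)-1-iodo-2,6-dimethylhepta-1,6-dien-4-ol, 15 (2E)-3-methylpent-2-en-4-yn-1-ol
Product: 16 (2E,6E,9S)-3,7,11-trimethyldodeca-2,6,11-trien-4-yne-1,9-diol
Conditions: 15 (1.2 equiv), PdCl2(PPh3)2 (3 mol%), CuI (6 mol%), Et3N, THF, rt
Reagents that add atoms: none
Why: Sonogashira coupling joins the alkenyl iodide and the terminal alkyne with retention of both alkene geometries and tolerates the free hydroxyls; the C9=C10 geometry of the target is thus bought in with 15.

**Step 9**
Reactants: 16 (2E,6E,9S)-3,7,11-trimethyldodeca-2,6,11-trien-4-yne-1,9-diol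
Product: 18 open-chain C15 tributylphosphonium chloride, via allylic chloride 17 (not isolated)
Conditions: NCS (1.1 equiv), Me2S (1.3 equiv), CH2Cl2, −20 → 0 °C; then PBu3 (1.5 equiv), 0 °C → rt
Reagents that add atoms: N-chlorosuccinimide, O=C1CCC(=O)N1Cl; tributylphosphine, CCCCP(CCCC)CCCC
Why: Corey–Kim chlorination converts only the allylic alcohol into the chloride by SN2 (the saturated secondary alcohol is returned unchanged), and SN2 quaternisation with PBu3 follows in the same flask, so no allyl cation is formed and the 9E geometry is kept.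

**Step 10**
Reactants: 18 open-chain C15 tributylphosphonium chloride
Product: 19 ring-B C15 tributylphosphonium triflate
Conditions: CF3SO3H (3 equiv), (CF3)2CHOH–CH2Cl2 (1:4), −40 → −10 °C, 1 h; cold aq. NaHCO3, extract with CH2Cl2
Reagents that add atoms: trifluoromethanesulfonic acid, OS(=O)(=O)C(F)(F)F
Why: Proposed new method: Markovnikov protonation of the isolated isopropenyl group (the most basic π bond, since the acid-inert phosphonium group deactivates the dienyne) gives the C1 tertiary cation, C6 of the enyne alkene attacks it through a six-membered chair to give the C5 tertiary cation, and loss of the propargylic H-6 gives the tetrasubstituted conjugated enyne, while C3 is a spectator (its descriptor changes from S to R only through CIP priorities); the closest known reaction types are the H2SO4 cyclisation of pseudoionone to β-ionone and acid cyclisations of geranyl sulfones and acetates.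

**Step 11**
Reactants: 19 ring-B C15 tributylphosphonium triflate, 8 all-E ring-E C25 aldehyde
Product: 21 crocoxanthin (all-E,3R,6'R)-7,8-didehydro-β,ε-caroten-3-ol, via phosphonium ylide 20 (not isolated)
Conditions: 19 (1.2 equiv), NaOMe (2.5 equiv), CH2Cl2, 0 °C → rt, argon, dark
Reagents that add atoms: none
Why: Wittig olefination in which the allylic trialkylphosphonium ylide gives the new C11=C12 bond with high E selectivity, so no thermal or iodine equilibration (which would erode the 9E acetylenic geometry) is needed; neither stereocentre is touched and the free hydroxyl is tolerated.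

**Compound list**
1 | (3E,5E)-pseudoionone, (3E,5E)-6,10-dimethylundeca-3,5,9-trien-2-one | CC(=O)/C=C/C=C(\C)CCC=C(C)C | starting material
2 | (R)-α-ionone, (3E)-4-[(1R)-2,6,6-trimethylcyclohex-2-en-1-yl]but-3-en-2-one | CC1=CCCC(C)(C)[C@H]1/C=C/C(C)=O | intermediate
3 | vinyl-α-ionol, (1E)-3-methyl-1-[(1R)-2,6,6-trimethylcyclohex-2-en-1-yl]penta-1,4-dien-3-ol (both C3 epimers) | CC1=CCCC(C)(C)[C@H]1/C=C/C(C)(O)C=C | intermediate
4 | [(2E,4E)-3-methyl-5-[(1R)-2,6,6-trimethylcyclohex-2-en-1-yl]penta-2,4-dien-1-yl]triphenylphosphonium bromide | CC1=CCCC(C)(C)[C@H]1/C=C/C(C)=C/C[P+](c1ccccc1)(c1ccccc1)c1ccccc1.[Br-] | intermediate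
5 | (2E,4E,6E)-2,7-dimethylocta-2,4,6-trienedial | O=C/C(C)=C/C=C/C=C(C)/C=O | starting material
6 | phosphonium ylide of 4 | CC1=CCCC(C)(C)[C@H]1/C=C/C(C)=C/C=P(c1ccccc1)(c1ccccc1)c1ccccc1 | intermediate
7 | (2E,4E,6E,8Z,10E,12E)-isomer of 8 | CC1=CCCC(C)(C)[C@H]1/C=C/C(C)=C/C=C\C(C)=C\C=C\C=C(C)\C=O | intermediate
8 | (2E,4E,6E,8E,10E,12E)-2,7,11-trimethyl-13-[(1R)-2,6,6-trimethylcyclohex-2-en-1-yl]trideca-2,4,6,8,10,12-hexaenal | CC1=CCCC(C)(C)[C@H]1/C=C/C(C)=C/C=C/C(C)=C/C=C/C=C(C)/C=O | intermediate
9 | (S)-epichlorohydrin, (2S)-2-(chloromethyl)oxirane | ClC[C@@H]1CO1 | starting material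
10 | (2S)-1-chloro-4-methylpent-4-en-2-ol | ClC[C@@H](O)CC(C)=C | intermediate
11 | (2S)-2-(2-methylprop-2-en-1-yl)oxirane | CC(=C)C[C@H]1CO1 | intermediate
12 | (4S)-2-methylhept-1-en-6-yn-4-ol | C#CC[C@@H](O)CC(C)=C | intermediate
13 | dimethyl[(1E,4S)-4-(dimethylalumanyloxy)-2,6-dimethylhepta-1,6-dien-1-yl]alumane | C[Al](C)/C=C(\C)C[C@@H](O[Al](C)C)CC(C)=C | intermediate
14 | (1E,4S)-1-iodo-2,6-dimethylhepta-1,6-dien-4-ol | I/C=C(\C)C[C@@H](O)CC(C)=C | intermediate
15 | (2E)-3-methylpent-2-en-4-yn-1-ol | C#C/C(C)=C/CO | starting material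
16 | (2E,6E,9S)-3,7,11-trimethyldodeca-2,6,11-trien-4-yne-1,9-diol | OC/C=C(C)/C#C/C=C(\C)C[C@@H](O)CC(C)=C | intermediate
17 | (4S,6E,10E)-12-chloro-2,6,10-trimethyldodeca-1,6,10-trien-8-yn-4-ol | ClC/C=C(C)/C#C/C=C(\C)C[C@@H](O)CC(C)=C | intermediate
18 | tributyl[(2E,6E,9S)-9-hydroxy-3,7,11-trimethyldodeca-2,6,11-trien-4-yn-1-yl]phosphonium chloride | CCCC[P+](CCCC)(CCCC)C/C=C(C)/C#C/C=C(\C)C[C@@H](O)CC(C)=C.[Cl-] | intermediate
19 | tributyl[(2E)-5-[(4R)-4-hydroxy-2,6,6-trimethylcyclohex-1-en-1-yl]-3-methylpent-2-en-4-yn-1-yl]phosphonium trifluoromethanesulfonate | CCCC[P+](CCCC)(CCCC)C/C=C(C)/C#CC1=C(C)C[C@@H](O)CC1(C)C.[O-]S(=O)(=O)C(F)(F)F | intermediate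
20 | phosphonium ylide of 19 | CCCCP(CCCC)(CCCC)=C/C=C(C)/C#CC1=C(C)C[C@@H](O)CC1(C)C | intermediate
21 | crocoxanthin, (all-E,3R,6'R)-7,8-didehydro-β,ε-caroten-3-ol | CC1=CCCC(C)(C)[C@H]1/C=C/C(C)=C/C=C/C(C)=C/C=C/C=C(C)/C=C/C=C(\C)C#CC1=C(C)C[C@@H](O)CC1(C)C | target

**Count**
Total steps: 11. Longest linear sequence: 7 (steps 5 to 11, from 9 to 21).

**Three steps most likely to fail**

Step 1 (asymmetric cyclisation). Risks are low enantiomeric excess, erosion to achiral β-ionone, and catalyst inhibition by the ketone; one calibration run settles which enantiomer of the acid is used. Fallback: it sets out from 1 and gives up catalytic asymmetric induction for racemic ring closure plus resolution. 85% H3PO4 in toluene at 80 °C cyclises 1 to racemic α-ionone F1. Preparative chiral supercritical-fluid chromatography on a cellulose tris(3,5-dimethylphenylcarbamate) phase separates the enantiomers. The (R)-enantiomer is 2, where the route is rejoined.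

Step 10 (cyclisation of the phosphonium salt). Risks are retro-Prins loss of isobutene from the hydroxy-bearing C1 cation, five-membered closure at C5, protonation of the dienyne with E/Z scrambling, and methyl migration on over-exposure. Fallback: it sets out from 16 and moves the ring closure ahead of phosphorus introduction, onto a neutral O-acylated substrate.
- Ac2O/pyridine/DMAP gives the open-chain diacetate F2.
- ClSO3H in 2-nitropropane at −78 °C closes ring B to the cyclic diacetate F3; the acetoxy groups retard allylic ionisation and shut down the retro-Prins path.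
- K2CO3/MeOH gives the cyclic diol F4.
- NCS/Me2S converts only its allylic alcohol into the cyclic allylic chloride F5, which PBu3 quaternises in the same flask to the ring-B phosphonium chloride F6.
- NaOMe deprotonates F6 to ylide 20, where the route is rejoined.

Step 11 (final olefination). Risks are sluggish reaction of ylide 20 with the long polyenal and isomer mixtures that cannot be purified at the C40 stage. Fallback: it sets out from 19 and reverses the order of fragment union. Salt 19 with excess 5 and NaOMe in CH2Cl2 gives the ring-B C25 hydroxy ynal F7, which is purified by crystallisation at this smaller stage. F7 is then condensed with 4 (1,2-epoxybutane, EtOH, reflux, through ylide 6). This gives 21 together with its 11'Z isomer F8, which is converted to 21 by heating in heptane at 80 °C without iodine or light. The route is rejoined at 21.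

**Further compounds**
F1 | step 1 | racemic α-ionone | CC1=CCCC(C)(C)C1/C=C/C(C)=O
F2 | step 10 | (2E,6E,9S)-3,7,11-trimethyldodeca-2,6,11-trien-4-yne-1,9-diyl diacetate | CC(=O)OC/C=C(C)/C#C/C=C(\C)C[C@@H](OC(C)=O)CC(C)=C
F3 | step 10 | (2E)-5-[(4R)-4-acetoxy-2,6,6-trimethylcyclohex-1-en-1-yl]-3-methylpent-2-en-4-yn-1-yl acetate | CC(=O)OC/C=C(C)/C#CC1=C(C)C[C@@H](OC(C)=O)CC1(C)C
F4 | step 10 | (1R)-4-[(3E)-5-hydroxy-3-methylpent-3-en-1-yn-1-yl]-3,5,5-trimethylcyclohex-3-en-1-ol | OC/C=C(C)/C#CC1=C(C)C[C@@H](O)CC1(C)C
F5 | step 10 | (1R)-4-[(3E)-5-chloro-3-methylpent-3-en-1-yn-1-yl]-3,5,5-trimethylcyclohex-3-en-1-ol | ClC/C=C(C)/C#CC1=C(C)C[C@@H](O)CC1(C)C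
F6 | step 10 | tributyl[(2E)-5-[(4R)-4-hydroxy-2,6,6-trimethylcyclohex-1-en-1-yl]-3-methylpent-2-en-4-yn-1-yl]phosphonium chloride | CCCC[P+](CCCC)(CCCC)C/C=C(C)/C#CC1=C(C)C[C@@H](O)CC1(C)C.[Cl-]
F7 | step 11 | (2E,4E,6E,8E,10E)-13-[(4R)-4-hydroxy-2,6,6-trimethylcyclohex-1-en-1-yl]-2,7,11-trimethyltrideca-2,4,6,8,10-pentaen-12-ynal | O=C/C(C)=C/C=C/C=C(C)/C=C/C=C(\C)C#CC1=C(C)C[C@@H](O)CC1(C)C
F8 | step 11 | (11'Z)-isomer of 21 | CC1=CCCC(C)(C)[C@H]1/C=C/C(C)=C/C=C\C(C)=C\C=C\C=C(C)\C=C\C=C(/C)C#CC1=C(C)C[C@@H](O)CC1(C)C
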